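The substrate put in stays counted, as substrate, intermediate A, target, intermediate B, trapped intermediate or over-reaction product, so I asked how fast it entered target and how fast target left.

common to all: capture agent 1.00 mM

| charge | substrate | remark | time |
|---|---|---|---|
| east | 10 mM | one stirred flow tank at steady state, fed with the mixture as stated, mean residence time 15.0 d |  |
| south-east | 10 mM | a single well-mixed tank run continuously and read at steady state, 5.0 d in it on average |  |
| west | 10 mM | a closed flask charged with all of it at once and left for 5.0 d | 5.0 d |
| north-east | 10 mM (fed, over 5.00 d) | all but substrate at the start; substrate goes in evenly over 5.00 d, the run ends at 5.0 d | 5.0 d |

    intermediate A → intermediate B (k1 = 0.0064 /h)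
    substrate ⇌ intermediate A (K2 = 0.18, k2 = 0.0079 /h)
    target → over-reaction product (k3 = 0.011 /h)
    intermediate A → target (k4 = 0.38 /h)
    target ⇌ intermediate B (K5 = 14, k5 = 0.0064 /h)
    capture agent + intermediate A → trapped intermediate (k6 = 3.0 /M/h)

* the set-up with the highest amount of target at the outlet or at the end, in percent of the substrate put in ("none" if the first two lie within 2 percentage points) (east / south-east / west / north-east / none)
* amount of target at the outlet or at the end, in percent of the substrate put in, east
* amount of target at the outlet or at the end, in percent of the substrate put in, south-east
* amount of target at the outlet or at the end, in percent of the substrate put in, west
* amount of target at the outlet or at the end, in percent of the substrate put in, north-east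

- the stated concentrations are those of everything mixed, before any reaction; amounts are the same in each set-up
- the feed brings no volume worth counting
- run time (west): 5.0 d

**Two constants.** Intermediate A went on to target at 0.38 /h, faster than substrate formed it at 0.0079 /h, so I held [intermediate A] quasi-steady. Substrate then drained at 0.00710 /h, and 97.6% of the drained substrate reached target. Target left at 0.0174 /h, the sum of its forward steps; I dropped the return from intermediate B, whose constant 4.57 × 10⁻⁴ /h is smaller than the forward 0.0064 /h.

**Both ends.** For west, a target that was never lost gave a ceiling of 56.0%. A target lost so quickly that it merely followed [substrate] gave a floor of 17.0%. I expected west between them and nearer the floor, because the loss constant is 2.45 times the drain constant, yet [target] lags behind a falling [substrate].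

**The join.** The consecutive solution with these two constants gave 20.4% for west. Its maximum came at 3.63 d: this is the crest time, the moment at which a batch with these two constants makes target as fast as it loses it. West ran past it.

**Other vessels.** The same constants gave 9.66% for east and 14.5% for south-east, whose mean residence time equals 5.0 d. The even feed of north-east gave 17.1%. My choice was west.

**The forecast.** It said west, with 10.1% for east, 14.7% for south-east, 20.6% for west and 16.7% for north-east, on the grounds that “target is a consecutive product”. It put the peak near 100 h, and my crest time was 87.0 h.

**The flask.** The simulation gave 10.1% for east, 14.5% for south-east, 20.7% for west and 16.7% for north-east, with west highest. In west, each step taken net, target was made 1.60 times as fast as it was used at 1.98 d and 0.851 times as fast at 5.00 d, moments on either side of the reckoned crest time of 3.63 d. The west flask left until 8.0 d, further past the reckoned crest, held target at 15.4% of the substrate charged, and the consecutive solution gave 14.8% there.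

Its constants are those of an exercise; the run is a simulation.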